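## The problem

Eremophilane numbering is used throughout: ring A is C1–C5 with C10, ring B is C5–C10, C14 is the methyl on C5, C15 the methyl on C4, and C11 the carbinol carbon on C7.

The target 28 is a 4,5-dimethyl decalin whose ring B is a cross-conjugated 6,9-dien-8-one with a tertiary alcohol at C11. Its ring A carries three contiguous stereocentres, C3 (R, acylated carbinol), C4 (R) and the quaternary C5 (R). The two methyls are cis and O3 is trans to both. C5 is the hard centre: it is quaternary and flanked by a methine and two sp2 carbons. Once C4 and C5 exist, C3 is difficult to correct, so the three are best set in one event. The fragile groups are the dienone (acid-induced dienone–phenol rearrangement, conjugate addition), the tertiary alcohol (dehydration) and the (Z)-β-methylsulfanyl acrylate. The acrylate is oxidised at sulfur, isomerised by nucleophiles and poisons hydrogenation catalysts, so it must arrive last. The enabling feature is that C3–O, C4–CH3 and C5–CH3 lie on three consecutive atoms of ring A. That is the imprint of an (E)-2-methylbut-2-enoyl dienophile (C4=C5, activated by a C6 carbonyl inside ring B) adding to a 1-oxygenated (E,E)-diene (C3=C2–C1=C10) tied to it through C6–C9. C10, the fourth centre of such a cycloaddition, becomes sp2 in 28, so only the C3/C4/C5 relationship has to survive.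

## Retrosynthesis

**C3–O acyl bond.** Cutting the ester gives diol 22 and acid 26. The sulfur-bearing push–pull acrylate would not survive hydride, hypervalent iodine, palladium or strong base, so it goes on last. The forward reaction must acylate the hindered secondary C3–OH beside the tertiary C11–OH without Z to E isomerisation.

**Vinylic C–S bond of the acid.** Acid 26 is traced through ester 25 to enol tosylate 24 and formyl ester 23. Acid-mediated condensation of a thiol with 23 would favour sulfur trans to the ester. A chelation-controlled Z enol sulfonate followed by addition–elimination with retention fixes the required geometry instead.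

**C7–C11 and the two ring B alkenes.** Diol 22 comes from silyl ether 21, and 21 from ketol 19 by double dehydrogenation. Ketol 19 comes from enone 16 and acetone 17 by conjugate reduction and aldol capture. The neighbouring option, thiolate Michael–aldol–elimination on a preformed dienone, is redox-neutral but one step longer and builds a very crowded C6/C7 array. Hydride addition to 16 gives the C7 enolate regiospecifically with C6 as a methylene. Enone 16 lacks C11–C13 and one alkene. The forward steps ask for 1,4-selectivity, capture by a ketone, and dehydrogenation that spares the tertiary alcohol.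

**Functional-group changes back to the cycloadduct.** Enone 16 arises from alcohol 15 (ketal hydrolysis and loss of the C6 hydroxyl), 15 from ketone 14, and 14 from alkene 13. The C6 oxygen is kept up to this point because it is the activator of the dienophile. Hydrogenation must come before any enone exists, and the acid step must leave the silyl ether intact.

**C3–C4 and C5–C10 (key disconnection).** Cycloadduct 13 opens to the achiral, acyclic trienone 12. Cutting C4–C5 alone, or C5–C6 with C5–C10, would build one or two of the ring A centres at a time from precursors that already hold the others. This cut makes C3, C4 and C5 together from alkene geometry. The forward step needs endo selectivity, one enone face and an E,E diene.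

**C5–C6 bond.** Trienone 12 is cut at the ketone into Weinreb amide 9 and the vinyllithium 11 from bromide 10. The ketone is installed after the dienol ether because an enolisable enone would compete with the aldehyde in the silylation. The forward step needs an organolithium that leaves the silyl dienol ether alone and keeps the alkene geometry.

**Dienol ether, C1=C2, amide, ketal and C9–C10.** Dienol ether 9 comes from enal 8 by O-silylation and γ-deprotonation. Enal 8 comes from alkene 6 and crotonaldehyde 7 by cross-metathesis. Amide 6 is reached from ester 5, ketal 5 from keto ester 4, and 4 from acetoacetate 1 and allyl bromide 2 through dianion 3. Direct alkylation with a 1,4-dihalobutene was set aside: the resulting allylic halide can cyclise onto its own β-keto ester and would still need an oxidation. The forward steps need E-selective metathesis and control of the new C10=C1 geometry.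

## Roads not taken

**Alternative 1: dearomatising para-alkylation.** The cut is C4–C5, with ring B drawn as a phenol. The phenoxide of mesylate A1 would attack the secondary C4 mesylate through its para carbon C5 with inversion, giving dienone A2.
- Merits: ring B arrives complete, with the C8 oxygen, both alkenes and the C11 carbinol. A2 is two steps from 28, whereas the chosen plan needs six steps after its key step to reach 22. C3 and C4 can be set in an open chain by standard asymmetric methods.
- Weak points: the substitution is at a secondary carbon and creates a quaternary centre from a tetrasubstituted arene carbon. E2 loss of the mesylate and intermolecular O-alkylation compete. The C5 configuration depends on which face of the flat phenoxide the chain presents, which is a conformational preference and not a geometric necessity.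
- Comparison: this road is clearly shorter and avoids all redox work on ring B. Against that, the chosen plan fixes the cis C14/C15 relationship and C3 by alkene geometry in a suprafacial step.

**Alternative 2: terpene cyclase.** The cut removes both ring bonds of the decalin (C6–C7 and C5–C10) and returns to farnesyl diphosphate A3. Aristolochene synthase would fold and ionise A3, close both rings, shift a hydride to C4 and a methyl to C5, and release (+)-aristolochene A4.
- Merits: one step makes the skeleton with C4 and C5 in the correct absolute configuration. No chemical route, including the chosen one, matches this for ring construction or enantiocontrol.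
- Weak points: A4 is a hydrocarbon. C8 allylic oxidation, C11 hydration and C6–C7 dehydrogenation are conceivable, but C3 is an unactivated methylene far from any handle. A site- and stereoselective C3 hydroxylation would need an engineered oxygenase, and the route needs protein expression.
- Comparison: better on skeleton and absolute configuration. The chosen plan answers with O3 being built in during the ring-forming step.

**Alternative 3: double Michael annulation.** The cuts are C5–C10 and C5–C6. The ester enolate of ynenone A5 would add 6-exo-dig to C10, and the resulting C5 carbanion would then add to C6 of the vinyl ketone, giving bicycle A6.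
- Merits: both rings form around C5 in one base-mediated operation. A6 already has the 9-en-8-one, so no C6 oxygen must be removed and C7 can be functionalised by a plain α′-aldol with acetone 17. That is a better ring B oxidation pattern than in 13.
- Weak points: C5 carries an ester where C14 must be, costing about three steps at a neopentyl centre. The C5 configuration rests on 1,2-induction from C4 in the second Michael step. A5 needs its own asymmetric synthesis of C3/C4 and contains a doubly electrophilic ynenone prone to polymerisation.
- Comparison: equal or better for ring B. The chosen plan sets C3, C4 and C5 in one stereospecific event and needs no C14 adjustment.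

Key step: step 7

Assumption: the (S)-configured oxazaborolidinium catalyst is taken to leave the C4 Re/C5 Si face of the bound enone open; if the opposite sense is found, the (R)-catalyst is used and nothing else changes.

Assumption: ethyl 2-methyl-3-oxopropanoate 23, (E)-2-bromobut-2-ene 10 and triisopropylsilyl triflate are taken as commercial.

## Route

Step 1
Reactants: 1 ethyl acetoacetate; 2 allyl bromide
Product: 4 ethyl 3-oxohept-6-enoate, via acetoacetate dianion 3 (not isolated)
Conditions: NaH, THF, 0 °C; n-BuLi, 0 °C; then 2, 0 °C to rt; aq. NH4Cl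
Reagents that add atoms: none
Why: γ-alkylation of the acetoacetate dianion; the more basic terminal carbanion reacts first, so C9–C10 forms without α-alkylation, and no stereocentre arises.

Step 2
Reactants: 4 ethyl 3-oxohept-6-enoate
Product: 5 ethyl 2-[2-(but-3-en-1-yl)-1,3-dioxolan-2-yl]acetate
Conditions: HOCH2CH2OH, TsOH·H2O (cat.), benzene, reflux, Dean–Stark trap
Reagents that add atoms: ethylene glycol, OCCO
Why: acid-catalysed ketalisation with azeotropic removal of water; it masks C8 and blocks enolisation between C6 and C8.

Step 3
Reactants: 5 ethyl 2-[2-(but-3-en-1-yl)-1,3-dioxolan-2-yl]acetate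
Product: 6 2-[2-(but-3-en-1-yl)-1,3-dioxolan-2-yl]-N-methoxy-N-methylacetamide
Conditions: MeNH(OMe)·HCl, i-PrMgCl, THF, −20 to 0 °C
Reagents that add atoms: N,O-dimethylhydroxylamine hydrochloride, CNOC.Cl
Why: Weinreb amide formation by aminolysis of the ester with the magnesium amide; the weakly basic amide should not trigger β-elimination of the ketal.

Step 4
Reactants: 6 2-[2-(but-3-en-1-yl)-1,3-dioxolan-2-yl]-N-methoxy-N-methylacetamide; 7 (E)-crotonaldehyde
Product: 8 (E)-N-methoxy-N-methyl-2-[2-(5-oxopent-3-en-1-yl)-1,3-dioxolan-2-yl]acetamide
Conditions: 7 (5 equiv), second-generation Hoveyda–Grubbs catalyst [1,3-dimesitylimidazolidin-2-ylidene]dichloro(2-isopropoxybenzylidene)ruthenium (3 mol%), CH2Cl2, 40 °C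
Reagents that add atoms: none
Why: olefin cross-metathesis of a terminal alkene with an enal partner, driven by loss of propene; it should give the conjugated E enal with C1=C2 and C3 as the aldehyde.

Step 5
Reactants: 8 (E)-N-methoxy-N-methyl-2-[2-(5-oxopent-3-en-1-yl)-1,3-dioxolan-2-yl]acetamide
Product: 9 N-methoxy-N-methyl-2-{2-[(2E,4E)-5-(triisopropylsilyloxy)penta-2,4-dien-1-yl]-1,3-dioxolan-2-yl}acetamide
Conditions: i-Pr3SiOTf, Et3N, Et2O, −78 to 0 °C; purification on Et3N-deactivated silica
Reagents that add atoms: triisopropylsilyl triflate, CC(C)[Si](C(C)C)(C(C)C)OS(=O)(=O)C(F)(F)F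
Why: soft enolisation (O-silylation of the aldehyde, then γ-deprotonation at C10 by the amine); the s-trans enal fixes the E enol ether, the late deprotonation of the oxocarbenium ion is expected to favour E at C10=C1, and the amide and ketal are much less reactive towards the silyl triflate than the aldehyde.

Step 6
Reactants: 9 N-methoxy-N-methyl-2-{2-[(2E,4E)-5-(triisopropylsilyloxy)penta-2,4-dien-1-yl]-1,3-dioxolan-2-yl}acetamide; 10 (E)-2-bromobut-2-ene
Product: 12 (E)-3-methyl-1-{2-[(2E,4E)-5-(triisopropylsilyloxy)penta-2,4-dien-1-yl]-1,3-dioxolan-2-yl}pent-3-en-2-one, via (Z)-but-2-en-2-yllithium 11 (not isolated)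
Conditions: 10, t-BuLi (2 equiv), Et2O, −78 °C; then 9, THF, −78 °C; aq. NH4Cl at −78 °C; product kept cold
Reagents that add atoms: none
Why: bromine–lithium exchange with retention of alkene geometry, then Weinreb ketone synthesis; the chelated tetrahedral adduct prevents over-addition, and the bulky silyl dienol ether should tolerate the organolithium at −78 °C.

Step 7
Reactants: 12 (E)-3-methyl-1-{2-[(2E,4E)-5-(triisopropylsilyloxy)penta-2,4-dien-1-yl]-1,3-dioxolan-2-yl}pent-3-en-2-one
Product: 13 (3R,4R,5S,10S)-8,8-(ethylenedioxy)-3-(triisopropylsilyloxy)-11,12,13-trinoreremophil-1-en-6-one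
Conditions: (S)-3,3-diphenyl-1-(o-tolyl)tetrahydro-1H,3H-pyrrolo[1,2-c][1,3,2]oxazaborole (20 mol%), Tf2NH (18 mol%), CH2Cl2, −78 to −20 °C
Reagents that add atoms: none
Why: Proposed new method: the cationic boron Lewis acid binds the C6 ketone and lowers the enone LUMO so that the tethered diene adds across C4=C5 in one concerted but asynchronous [4+2] event while its chiral pocket leaves one enone face open; the closest known reaction type is the oxazaborolidinium-catalysed intramolecular or transannular Diels–Alder reaction of trienals and trienones, together with the uncatalysed cyclisation of 1,7,9-decatrien-3-ones. Ring A (C1–C5 and C10) is the cyclohexene made by the cycloaddition itself. Ring B (C5–C10) closes at the same time as the fused six-membered ring spanned by the four-atom tether C6–C9, which also enforces the C3–C4/C5–C10 pairing against the electronic preference of a 1-silyloxydiene. C4 and C5 take their cis methyl groups from the E geometry of the dienophile through suprafacial addition. C3 is tied to C10 by the E,E diene (O3 and C9 cis), and the endo position of the coordinated C6 carbonyl under the diene makes the ring fusion cis and places O3 trans to C14 and C15. The absolute configuration of all four centres is decided by the catalyst, which has to deliver the diene to the C4 Re/C5 Si face. The step needs endo over exo selectivity (in-tether, Lewis-acid-bound carbonyl), facial selectivity (catalyst) and a geometrically pure reacting diene (the 3Z isomer cannot reach the cisoid conformer at this temperature and stays behind).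

Step 8
Reactants: 13 (3R,4R,5S,10S)-8,8-(ethylenedioxy)-3-(triisopropylsilyloxy)-11,12,13-trinoreremophil-1-en-6-one
Product: 14 (3R,4R,5S,10R)-8,8-(ethylenedioxy)-3-(triisopropylsilyloxy)-11,12,13-trinoreremophilan-6-one
Conditions: H2 (1 atm), Pd/C, EtOAc, rt
Reagents that add atoms: none
Why: heterogeneous hydrogenation of the cis-disubstituted ring alkene before any enone exists; ketone, ketal and silyl ether are inert, and no centre is changed (the C10 descriptor changes only by priority).

Step 9
Reactants: 14 (3R,4R,5S,10R)-8,8-(ethylenedioxy)-3-(triisopropylsilyloxy)-11,12,13-trinoreremophilan-6-one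
Product: 15 (3R,4R,5S,10R)-8,8-(ethylenedioxy)-3-(triisopropylsilyloxy)-11,12,13-trinoreremophilan-6-ol (C6 epimers)
Conditions: NaBH4, MeOH–THF, 0 °C to rt
Reagents that add atoms: none
Why: borohydride reduction of the neopentyl ketone; the C6 configuration is not controlled and is erased in step 10.

Step 10
Reactants: 15 (3R,4R,5S,10R)-8,8-(ethylenedioxy)-3-(triisopropylsilyloxy)-11,12,13-trinoreremophilan-6-ol (C6 epimers)
Product: 16 (3R,4R,5R,10R)-3-(triisopropylsilyloxy)-11,12,13-trinoreremophil-6-en-8-one
Conditions: TsOH·H2O, acetone–H2O, 56 °C
Reagents that add atoms: water, O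
Why: acid hydrolysis of the dioxolane, then acid-catalysed β-elimination of water from the β-hydroxy ketone through its enol, giving the conjugated enone; a secondary triisopropylsilyl ether should withstand these conditions.

Step 11
Reactants: 16 (3R,4R,5R,10R)-3-(triisopropylsilyloxy)-11,12,13-trinoreremophil-6-en-8-one; 17 acetone
Product: 19 (3R,4R,5S,10R)-11-hydroxy-3-(triisopropylsilyloxy)eremophilan-8-one (C7 epimers), via lithium C7 enolate 18 (not isolated)
Conditions: LiBH(s-Bu)3, THF, −78 °C; then ZnCl2, 17, −78 to −40 °C; AcOH quench at −78 °C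
Reagents that add atoms: none
Why: conjugate hydride addition to the enone (β-carbon C6 bears no further substituent) gives the C7 enolate regiospecifically, and the zinc-mediated aldol with acetone forms C7–C11; the C7 configuration is immaterial because step 12 makes C7 sp2.

Step 12
Reactants: 19 (3R,4R,5S,10R)-11-hydroxy-3-(triisopropylsilyloxy)eremophilan-8-one (C7 epimers)
Product: 21 (3R,4R,5R)-11-hydroxy-3-(triisopropylsilyloxy)eremophila-6,9-dien-8-one, via 9-en-8-one ketol 20 (not isolated)
Conditions: IBX (4 equiv), DMSO, 70 °C
Reagents that add atoms: none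
Why: two successive α,β-dehydrogenations of the ketone by the hypervalent iodine oxidant through its enols (ketone to enone to cross-conjugated dienone); the tertiary alcohol cannot be oxidised, and C7 and C10 lose their stereochemistry as required.

Step 13
Reactants: 21 (3R,4R,5R)-11-hydroxy-3-(triisopropylsilyloxy)eremophila-6,9-dien-8-one
Product: 22 (3R,4R,5R)-3,11-dihydroxyeremophila-6,9-dien-8-one
Conditions: Bu4NF, AcOH, THF, rt to 40 °C
Reagents that add atoms: none
Why: fluoride cleavage of the silyl ether, buffered so that the dienone is not exposed to free alkoxide; C3 is untouched.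

Step 14
Reactants: 23 ethyl 2-methyl-3-oxopropanoate
Product: 24 ethyl (2Z)-2-methyl-3-(tosyloxy)prop-2-enoate
Conditions: TsCl, Me2NCH2CH2NMe2, LiCl, MeCN, 0 °C
Reagents that add atoms: p-toluenesulfonyl chloride, Cc1ccc(cc1)S(Cl)(=O)=O
Why: O-sulfonylation of the lithium-chelated enolate of the formyl ester, in which the enolate oxygen and the ester are held cis, should give the Z enol tosylate.

Step 15
Reactants: 24 ethyl (2Z)-2-methyl-3-(tosyloxy)prop-2-enoate
Product: 25 ethyl (2Z)-2-methyl-3-(methylsulfanyl)prop-2-enoate
Conditions: NaSMe, THF, 0 °C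
Reagents that add atoms: sodium methanethiolate, [Na+].[S-]C
Why: vinylic substitution by addition–elimination; thiolates normally displace β-leaving groups of acrylates with retention, which keeps sulfur cis to the ester.

Step 16
Reactants: 25 ethyl (2Z)-2-methyl-3-(methylsulfanyl)prop-2-enoate
Product: 26 (2Z)-2-methyl-3-(methylsulfanyl)prop-2-enoic acid
Conditions: LiOH, THF–H2O, rt; then 1 M HCl
Reagents that add atoms: lithium hydroxide, [Li+].[OH-]
Why: saponification of the ethyl ester; the vinylogous thiocarbonate is a poor Michael acceptor for hydroxide at rt, so the geometry should hold.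

Step 17
Reactants: 22 (3R,4R,5R)-3,11-dihydroxyeremophila-6,9-dien-8-one; 26 (2Z)-2-methyl-3-(methylsulfanyl)prop-2-enoic acid
Product: 28 (3R,4R,5R)-11-hydroxy-8-oxoeremophila-6,9-dien-3-yl (2Z)-2-methyl-3-(methylsulfanyl)prop-2-enoate, via mixed anhydride 27 (not isolated)
Conditions: 26, 2,4,6-trichlorobenzoyl chloride, Et3N, THF, 0 °C; then 22, DMAP (0.2 equiv), toluene, 0 °C to rt
Reagents that add atoms: none
Why: Yamaguchi esterification; only the secondary C3 hydroxyl is acylated (the tertiary C11–OH is inert), C3 keeps its configuration because the C–O bond is not broken, and low DMAP loading at low temperature limits reversible conjugate addition that could isomerise the Z acrylate.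

## Compound list

1 | ethyl acetoacetate | CCOC(=O)CC(C)=O | starting material
2 | allyl bromide | C=CCBr | starting material
3 | ethyl acetoacetate dianion (sodium lithium salt) | [Na+].[Li+].[CH2-]C(=O)[CH-]C(=O)OCC | intermediate
4 | ethyl 3-oxohept-6-enoate | CCOC(=O)CC(=O)CCC=C | intermediate
5 | ethyl 2-[2-(but-3-en-1-yl)-1,3-dioxolan-2-yl]acetate | CCOC(=O)CC1(CCC=C)OCCO1 | intermediate
6 | 2-[2-(but-3-en-1-yl)-1,3-dioxolan-2-yl]-N-methoxy-N-methylacetamide | CON(C)C(=O)CC1(CCC=C)OCCO1 | intermediate
7 | (E)-crotonaldehyde | C/C=C/C=O | starting material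
8 | (E)-N-methoxy-N-methyl-2-[2-(5-oxopent-3-en-1-yl)-1,3-dioxolan-2-yl]acetamide | CON(C)C(=O)CC1(CC/C=C/C=O)OCCO1 | intermediate
9 | N-methoxy-N-methyl-2-{2-[(2E,4E)-5-(triisopropylsilyloxy)penta-2,4-dien-1-yl]-1,3-dioxolan-2-yl}acetamide | CON(C)C(=O)CC1(C/C=C/C=C/O[Si](C(C)C)(C(C)C)C(C)C)OCCO1 | intermediate
10 | (E)-2-bromobut-2-ene | C/C=C(\C)Br | starting material
11 | (Z)-but-2-en-2-yllithium | C/C=C(\C)[Li] | intermediate
12 | (E)-3-methyl-1-{2-[(2E,4E)-5-(triisopropylsilyloxy)penta-2,4-dien-1-yl]-1,3-dioxolan-2-yl}pent-3-en-2-one | C/C=C(\C)C(=O)CC1(OCCO1)C/C=C/C=C/O[Si](C(C)C)(C(C)C)C(C)C | intermediate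
13 | (3R,4R,5S,10S)-8,8-(ethylenedioxy)-3-(triisopropylsilyloxy)-11,12,13-trinoreremophil-1-en-6-one (cis-fused cycloadduct) | CC(C)[Si](C(C)C)(C(C)C)O[C@@H]1C=C[C@@H]2CC3(OCCO3)CC(=O)[C@]2(C)[C@H]1C | intermediate
14 | (3R,4R,5S,10R)-8,8-(ethylenedioxy)-3-(triisopropylsilyloxy)-11,12,13-trinoreremophilan-6-one | CC(C)[Si](C(C)C)(C(C)C)O[C@@H]1CC[C@@H]2CC3(OCCO3)CC(=O)[C@]2(C)[C@H]1C | intermediate
15 | (3R,4R,5S,10R)-8,8-(ethylenedioxy)-3-(triisopropylsilyloxy)-11,12,13-trinoreremophilan-6-ol, C6 epimers | CC(C)[Si](C(C)C)(C(C)C)O[C@@H]1CC[C@@H]2CC3(OCCO3)CC(O)[C@]2(C)[C@H]1C | intermediate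
16 | (3R,4R,5R,10R)-3-(triisopropylsilyloxy)-11,12,13-trinoreremophil-6-en-8-one | CC(C)[Si](C(C)C)(C(C)C)O[C@@H]1CC[C@@H]2CC(=O)C=C[C@]2(C)[C@H]1C | intermediate
17 | acetone | CC(C)=O | starting material
18 | lithium (3R,4R,5S,10R)-3-(triisopropylsilyloxy)-11,12,13-trinoreremophil-7-en-8-olate | CC(C)[Si](C(C)C)(C(C)C)O[C@@H]1CC[C@@H]2CC([O-])=CC[C@]2(C)[C@H]1C.[Li+] | intermediate
19 | (3R,4R,5S,10R)-11-hydroxy-3-(triisopropylsilyloxy)eremophilan-8-one, C7 epimers | CC(C)[Si](C(C)C)(C(C)C)O[C@@H]1CC[C@@H]2CC(=O)C(C(C)(C)O)C[C@]2(C)[C@H]1C | intermediate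
20 | (3R,4R,5R)-11-hydroxy-3-(triisopropylsilyloxy)eremophil-9-en-8-one, C7 epimers | CC(C)[Si](C(C)C)(C(C)C)O[C@@H]1CCC2=CC(=O)C(C(C)(C)O)C[C@]2(C)[C@H]1C | intermediate
21 | (3R,4R,5R)-11-hydroxy-3-(triisopropylsilyloxy)eremophila-6,9-dien-8-one | CC(C)[Si](C(C)C)(C(C)C)O[C@@H]1CCC2=CC(=O)C(C(C)(C)O)=C[C@]2(C)[C@H]1C | intermediate
22 | (3R,4R,5R)-3,11-dihydroxyeremophila-6,9-dien-8-one | O[C@@H]1CCC2=CC(=O)C(C(C)(C)O)=C[C@]2(C)[C@H]1C | intermediate
23 | ethyl 2-methyl-3-oxopropanoate | CCOC(=O)C(C)C=O | starting material
24 | ethyl (2Z)-2-methyl-3-(tosyloxy)prop-2-enoate | CCOC(=O)/C(C)=C\OS(=O)(=O)c1ccc(C)cc1 | intermediate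
25 | ethyl (2Z)-2-methyl-3-(methylsulfanyl)prop-2-enoate | CCOC(=O)/C(C)=C\SC | intermediate
26 | (2Z)-2-methyl-3-(methylsulfanyl)prop-2-enoic acid | CS/C=C(/C)C(=O)O | intermediate
27 | (2Z)-2-methyl-3-(methylsulfanyl)prop-2-enoic 2,4,6-trichlorobenzoic anhydride | CS/C=C(/C)C(=O)OC(=O)c1c(Cl)cc(Cl)cc1Cl | intermediate
28 | (3R,4R,5R)-11-hydroxy-8-oxoeremophila-6,9-dien-3-yl (2Z)-2-methyl-3-(methylsulfanyl)prop-2-enoate | CS/C=C(/C)C(=O)O[C@@H]1CCC2=CC(=O)C(C(C)(C)O)=C[C@]2(C)[C@H]1C | target

## Step count and least certain steps

Total step count: 17. Longest linear sequence: 14 (steps 1–13 and 17); steps 14–16 make the acid side chain.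

**Step 7 (key step, proposed new method).** Three things may go wrong. Facial discrimination may be weak or of the wrong sense, because this α-methyl enone lacks the α-hydrogen contact that orients simpler enones on the catalyst. The silyl group may transfer from the dienol ether to the activated ketone, opening a racemic silylium-catalysed channel and vinylogous Michael oligomerisation. Turnover may be slow, because the tether enforces the electronically disfavoured orientation, and any exo leakage would invert C3 relative to C4 and C5. Fallback with known chemistry: trienone 12 is cyclised without catalyst in toluene at 110 °C with BHT, as decatrienones of this type are known to do. This gives the racemate, that is 13 together with the enantiomer of cycloadduct 13 F1. The two are separated by chromatography on an amylose tris(3,5-dimethylphenylcarbamate) stationary phase, and the route is rejoined at 13.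

**Step 5.** The γ-deprotonation may favour the 3Z isomer kinetically, and the dienol ether may hydrolyse on silica. Either would starve the key step of the reactive E,E diene. Fallback: the geometric mixture of 9 is equilibrated by reversible thiyl-radical addition (catalytic PhSSPh, visible light, benzene, rt) towards the thermodynamically preferred E,E isomer before step 6. The route is rejoined at 9 and no compound outside the list is made (entry F0).

**Step 11.** Hydride may attack the carbonyl instead of the hindered β-carbon next to the quaternary C5, and the aldol with a ketone may revert or lose out to proton transfer. Fallback: enone 16 is converted by RhCl(PPh3)3-catalysed 1,4-hydrosilylation with Et3SiH into the triethylsilyl enol ether (3R,4R,5S,10R)-8-(triethylsilyloxy)-3-(triisopropylsilyloxy)-11,12,13-trinoreremophil-7-ene F2. A TiCl4-mediated Mukaiyama aldol of F2 with acetone 17 at −78 °C then gives 19.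

**Step 12.** The tertiary alcohol may dehydrate or the ketol may undergo retro-aldol cleavage at 70 °C, and the second dehydrogenation at the substituted α-carbon C7 may stall. Fallback: enone 16 is dehydrogenated once with IBX to the dienone (3R,4R,5R)-3-(triisopropylsilyloxy)-11,12,13-trinoreremophila-6,9-dien-8-one F3. Me2AlSPh adds its thiolate to C6 of F3, and the aluminium enolate is trapped with acetone 17 to give the adduct (3R,4R,5R)-11-hydroxy-6-(phenylsulfanyl)-3-(triisopropylsilyloxy)eremophil-9-en-8-one F4. Oxidation with mCPBA at −78 °C gives the sulfoxide (3R,4R,5R)-11-hydroxy-6-(phenylsulfinyl)-3-(triisopropylsilyloxy)eremophil-9-en-8-one F5, which eliminates on warming to give 21. This path bypasses steps 11 and 12.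

**Step 10.** The silyl ether may be lost, or the dehydration of the neopentyl alcohol may stall at the β-hydroxy ketone. Fallback: alcohol 15 is deketalised under mild conditions (PPTS, acetone–water) to the β-hydroxy ketone (3R,4R,5S,10R)-6-hydroxy-3-(triisopropylsilyloxy)-11,12,13-trinoreremophilan-8-one F6. F6 is converted with MsCl and Et3N into the mesylate (3R,4R,5S,10R)-8-oxo-3-(triisopropylsilyloxy)-11,12,13-trinoreremophilan-6-yl methanesulfonate F7, and DBU eliminates it by E1cB to give 16.

## Further compounds

F1 | step 7 | (3S,4S,5R,10R)-8,8-(ethylenedioxy)-3-(triisopropylsilyloxy)-11,12,13-trinoreremophil-1-en-6-one (enantiomer of 13) | CC(C)[Si](C(C)C)(C(C)C)O[C@H]1C=C[C@H]2CC3(OCCO3)CC(=O)[C@@]2(C)[C@@H]1C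
F0 | step 5 | none | none
F2 | step 11 | (3R,4R,5S,10R)-8-(triethylsilyloxy)-3-(triisopropylsilyloxy)-11,12,13-trinoreremophil-7-ene | CC(C)[Si](C(C)C)(C(C)C)O[C@@H]1CC[C@@H]2CC(O[Si](CC)(CC)CC)=CC[C@]2(C)[C@H]1C
F3 | step 12 | (3R,4R,5R)-3-(triisopropylsilyloxy)-11,12,13-trinoreremophila-6,9-dien-8-one | CC(C)[Si](C(C)C)(C(C)C)O[C@@H]1CCC2=CC(=O)C=C[C@]2(C)[C@H]1C
F4 | step 12 | (3R,4R,5R)-11-hydroxy-6-(phenylsulfanyl)-3-(triisopropylsilyloxy)eremophil-9-en-8-one, C6 and C7 epimers | CC(C)[Si](C(C)C)(C(C)C)O[C@@H]1CCC2=CC(=O)C(C(C)(C)O)C(Sc3ccccc3)[C@]2(C)[C@H]1C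
F5 | step 12 | (3R,4R,5R)-11-hydroxy-6-(phenylsulfinyl)-3-(triisopropylsilyloxy)eremophil-9-en-8-one, C6 and C7 epimers | CC(C)[Si](C(C)C)(C(C)C)O[C@@H]1CCC2=CC(=O)C(C(C)(C)O)C(S(=O)c3ccccc3)[C@]2(C)[C@H]1C
F6 | step 10 | (3R,4R,5S,10R)-6-hydroxy-3-(triisopropylsilyloxy)-11,12,13-trinoreremophilan-8-one, C6 epimers | CC(C)[Si](C(C)C)(C(C)C)O[C@@H]1CC[C@@H]2CC(=O)CC(O)[C@]2(C)[C@H]1C
F7 | step 10 | (3R,4R,5S,10R)-8-oxo-3-(triisopropylsilyloxy)-11,12,13-trinoreremophilan-6-yl methanesulfonate, C6 epimers | CC(C)[Si](C(C)C)(C(C)C)O[C@@H]1CC[C@@H]2CC(=O)CC(OS(C)(=O)=O)[C@]2(C)[C@H]1C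
A1 | alternative 1 | (2R,3R)-3-(tert-butyldimethylsilyloxy)-5-[5-hydroxy-4-(2-hydroxypropan-2-yl)-2-methylphenyl]pentan-2-yl methanesulfonate | Cc1cc(C(C)(C)O)c(O)cc1CC[C@@H](O[Si](C)(C)C(C)(C)C)[C@@H](C)OS(C)(=O)=O
A2 | alternative 1 | (3R,4R,5R)-3-(tert-butyldimethylsilyloxy)-11-hydroxyeremophila-6,9-dien-8-one | CC(C)(C)[Si](C)(C)O[C@@H]1CCC2=CC(=O)C(C(C)(C)O)=C[C@]2(C)[C@H]1C
A3 | alternative 2 | (2E,6E)-farnesyl diphosphate | CC(C)=CCC/C(C)=C/CC/C(C)=C/COP(=O)(O)OP(=O)(O)O
A4 | alternative 2 | (+)-aristolochene | C1CCC2=CC[C@H](C(C)=C)C[C@]2(C)[C@H]1C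
A5 | alternative 3 | tert-butyl (3R,4R)-4-(tert-butyldimethylsilyloxy)-3-methyl-9-oxoundec-10-en-7-ynoate | C=CC(=O)C#CCC[C@@H](O[Si](C)(C)C(C)(C)C)[C@H](C)CC(=O)OC(C)(C)C
A6 | alternative 3 | tert-butyl (3R,4R,5S)-3-(tert-butyldimethylsilyloxy)-8-oxo-11,12,13-trinoreremophil-9-en-14-oate | CC(C)(C)[Si](C)(C)O[C@@H]1CCC2=CC(=O)CC[C@]2(C(=O)OC(C)(C)C)[C@H]1C
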